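## Retrosynthetic overview
1. Target 37 ⇐ ester hydrolysis and catalyst-controlled dearomative C6-prenylation (Tsuji–Trost) of the fully substituted 5,7-dihydroxychromanone 35. The quaternary centre is set last.
2. 35 ⇐ methanolysis of 34 ⇐ Negishi sp3–sp2 union of the C10 cyclobutylmethylzinc 33 (fragment A) with the C17 tricyclic aryl iodide 29 (fragment B).
3. Fragment A ⇐ Wolff ring contraction (five- to four-membered ring) of diazo ketone 5 ⇐ rhodium-catalysed asymmetric isopropenyl addition to 4,4-dimethylcyclopentenone.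
4. Fragment B ⇐ resorcinol → 3,5-dimethoxyphenol → Pechmann coumarin → asymmetric conjugate reduction → C8 acylation → lactone-to-chromanone ring switch → new lactone on the other phenol → iodination.
5. Ring order: cyclopentanone → cyclobutane (A). Arene → coumarin lactone → chromanone → second lactone (B). The arene is dearomatised at the end.

Assumption: the ligand antipode named in step 11 is assigned by analogy with the nearest precedents. The sense is checked on the first batch, and the mirror-image ligand is used if it is opposite. In step 20 whichever ligand antipode delivers the drawn C6 configuration is taken, the sense again being checked on the first batch.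

## Fragment A (cyclobutane)

Step 1
Reactants: 1 4,4-dimethylcyclopent-2-en-1-one; 2 potassium trifluoro(prop-1-en-2-yl)borate
Product: 3 (4R)-3,3-dimethyl-4-(prop-1-en-2-yl)cyclopentan-1-one
Conditions: [Rh(cod)2]PF6 (3 mol %), (R)-BINAP (3.3 mol %), toluene/H2O 20:1, 105 °C, sealed tube
Reagents that add atoms: none
Why: Hayashi–Miyaura rhodium-catalysed asymmetric 1,4-addition, in which (S)-BINAP gives (S)-3-substituted cyclopentanones in the parent series and the same face gives the (S) descriptor here, so (R)-BINAP sets the (R) carbon that becomes the isopropenyl-bearing cyclobutane carbon.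

Step 2
Reactants: 3 (4R)-3,3-dimethyl-4-(prop-1-en-2-yl)cyclopentan-1-one
Product: 5 (3R)-2-diazo-4,4-dimethyl-3-(prop-1-en-2-yl)cyclopentan-1-one, via 2-trifluoroacetyl ketone 4 (not isolated)
Conditions: LiN(SiMe3)2 (1.1 equiv), THF, −78 °C; CF3CO2CH2CF3 (1.2 equiv), −78 °C; 5 % HCl wash; crude, MsN3 (1.5 equiv), Et3N (1.5 equiv), H2O (1 equiv), MeCN, rt
Reagents that add atoms: methanesulfonyl azide CS(=O)(=O)N=[N+]=[N-]
Why: Danheiser detrifluoroacetylative diazo transfer (Regitz type), in which the bulky amide deprotonates the CH2 next to the CH rather than the neopentyl CH2 next to CMe2, and the activated trifluoroacetyl ketone takes N2 from mesyl azide with loss of the trifluoroacetyl group while the stereocentre is untouched.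

Step 3
Reactants: 5 (3R)-2-diazo-4,4-dimethyl-3-(prop-1-en-2-yl)cyclopentan-1-one
Product: 7 methyl (2R)-3,3-dimethyl-2-(prop-1-en-2-yl)cyclobutane-1-carboxylate (C1 epimer mixture), via ring-contracted ketene 6 (not isolated)
Conditions: hν (medium-pressure Hg lamp, Pyrex), MeOH, 0 °C
Reagents that add atoms: methanol CO
Why: Photochemical Wolff rearrangement, in which the s-Z-locked cyclic diazo ketone loses N2 with 1,2-shift of the C5 methylene to give a cyclobutylidene ketene that methanol traps, the new α-centre forming unselectively and being corrected in step 4.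

Step 4
Reactants: 7 methyl (2R)-3,3-dimethyl-2-(prop-1-en-2-yl)cyclobutane-1-carboxylate (C1 epimer mixture)
Product: 8 methyl (1R,2R)-3,3-dimethyl-2-(prop-1-en-2-yl)cyclobutane-1-carboxylate (trans)
Conditions: NaOMe (0.3 equiv), MeOH, 60 °C; chromatography
Reagents that add atoms: none
Why: Thermodynamic epimerisation through the ester enolate places the ester trans to the bulky neighbouring isopropenyl group, which sets the second cyclobutane stereocentre relative to the first.

Step 5
Reactants: 8 methyl (1R,2R)-3,3-dimethyl-2-(prop-1-en-2-yl)cyclobutane-1-carboxylate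
Product: 9 [(1R,2R)-3,3-dimethyl-2-(prop-1-en-2-yl)cyclobutyl]methanol
Conditions: LiAlH4, Et2O, 0 °C; H2O/NaOH work-up
Reagents that add atoms: none
Why: Standard hydride reduction of an ester, to which the isolated 1,1-disubstituted alkene and both stereocentres are inert.

Step 6
Reactants: 9 [(1R,2R)-3,3-dimethyl-2-(prop-1-en-2-yl)cyclobutyl]methanol
Product: 10 (1R,2R)-1-(iodomethyl)-3,3-dimethyl-2-(prop-1-en-2-yl)cyclobutane
Conditions: I2, PPh3, imidazole, CH2Cl2, 0 °C → rt, dark
Reagents that add atoms: iodine II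
Why: Appel-type (Garegg–Samuelsson) iodination displaces the oxyphosphonium by SN2 at the primary carbon, so no cyclobutylcarbinyl cation forms and neither rearrangement nor stereochemical change can occur.

## Fragment B (tricyclic aryl iodide)

Step 7
Reactants: 11 resorcinol
Product: 12 1,3-dimethoxybenzene
Conditions: MeI (2.5 equiv), K2CO3, acetone, reflux
Reagents that add atoms: iodomethane CI
Why: Williamson ether synthesis installs methyl ethers that survive the acidic and Lewis-acidic steps ahead.

Step 8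
Reactants: 12 1,3-dimethoxybenzene
Product: 14 3,5-dimethoxyphenol, via aryl pinacol boronate 13 (not isolated)
Conditions: [Ir(OMe)(cod)]2 (1.5 mol %), 4,4'-di-tert-butyl-2,2'-bipyridine (3 mol %), B2pin2 (0.55 equiv), THF, 80 °C; then KHSO5 (as 2KHSO5·KHSO4·K2SO4), acetone/H2O, rt
Reagents that add atoms: potassium peroxymonosulfate [K+].[O-]S(=O)(=O)OO
Why: Sterically governed iridium-catalysed C–H borylation (Ishiyama–Miyaura–Hartwig) attacks only the position meta to both methoxy groups, and ipso-oxidation of the boronate supplies the third oxygen of the phloroglucinol pattern.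

Step 9
Reactants: 15 methyl acetoacetate; 16 iodoethane
Product: 18 methyl 3-oxohexanoate, via acetoacetate dianion 17 (not isolated)
Conditions: NaH (1.1 equiv), THF, 0 °C; n-BuLi (1.05 equiv), 0 °C; EtI, 0 °C → rt; dilute HCl
Reagents that add atoms: none
Why: Huckin–Weiler dianion alkylation, in which the more basic terminal carbanion is ethylated selectively by SN2.

Step 10
Reactants: 14 3,5-dimethoxyphenol; 18 methyl 3-oxohexanoate
Product: 19 5,7-dimethoxy-4-propyl-2H-chromen-2-one
Conditions: 75 % H2SO4, 0 °C → rt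
Reagents that add atoms: none
Why: Pechmann condensation of a strongly activated phenol whose two ortho positions are equivalent, so a single coumarin forms.

Step 11
Reactants: 19 5,7-dimethoxy-4-propyl-2H-chromen-2-one
Product: 21 (4R)-5,7-dimethoxy-4-propylchroman-2-one, via boron enolate 20 (not isolated)
Conditions: CuCl (5 mol %), NaOt-Bu (5 mol %), (S)-DTBM-SEGPHOS (5.5 mol %), HBpin (1.5 equiv), toluene, rt; sat. aq. NH4Cl
Reagents that add atoms: none
Why: Copper hydride-catalysed asymmetric conjugate reduction (1,4-hydroboration of a coumarin), in which the ligand-bound CuH delivers hydride to one face of C4 and the boron enolate resists over-reduction, setting the (R) benzylic stereocentre.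

Step 12
Reactants: 21 (4R)-5,7-dimethoxy-4-propylchroman-2-one; 22 3-methylbut-2-enoyl chloride
Product: 23 (4R)-5,7-dimethoxy-8-(3-methylbut-2-enoyl)-4-propylchroman-2-one
Conditions: SnCl4 (2.5 equiv), CH2Cl2, −20 °C → rt
Reagents that add atoms: none
Why: Friedel–Crafts acylation goes to C8, which is para to the 5-OMe and flanked by the tied-back lactone oxygen, whereas C6 is buried between two methoxy groups, and the mild Lewis acid avoids ortho-demethylation.

Step 13
Reactants: 23 (4R)-5,7-dimethoxy-8-(3-methylbut-2-enoyl)-4-propylchroman-2-one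
Product: 25 methyl (3R)-3-(5,7-dimethoxy-2,2-dimethyl-4-oxochroman-8-yl)hexanoate, via ring-opened hydroxy enone ester 24 (not isolated)
Conditions: NaOMe (0.3 equiv), MeOH, 0 °C → rt
Reagents that add atoms: methanol CO
Why: Transesterification followed by intramolecular oxa-Michael addition, in which methoxide opens the aryl lactone and the only free phenoxide, ortho to the enone, closes the 2,2-dimethylchromanone, fixing the ring oxygen next to the side chain without touching the β-stereocentre.

Step 14
Reactants: 25 methyl (3R)-3-(5,7-dimethoxy-2,2-dimethyl-4-oxochroman-8-yl)hexanoate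
Product: 27 (10R)-5-hydroxy-2,2-dimethyl-10-propyl-2,3,9,10-tetrahydro-4H,8H-pyrano[2,3-f]chromene-4,8-dione, via dihydroxy ester 26 (not isolated)
Conditions: BBr3 (5 equiv), CH2Cl2, −78 °C → rt; H2O quench; crude, p-TsOH·H2O (10 mol %), toluene, 80 °C
Reagents that add atoms: none
Why: Lewis-acid aryl methyl ether cleavage followed by acid-catalysed lactonisation, in which the freed 7-OH is the only phenol next to the side chain and closes a six-membered lactone that masks the acid and the 7-OH together.

Step 15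
Reactants: 27 (10R)-5-hydroxy-2,2-dimethyl-10-propyl-2,3,9,10-tetrahydro-4H,8H-pyrano[2,3-f]chromene-4,8-dione
Product: 28 (10R)-5-hydroxy-6-iodo-2,2-dimethyl-10-propyl-2,3,9,10-tetrahydro-4H,8H-pyrano[2,3-f]chromene-4,8-dione
Conditions: NIS (1.05 equiv), TFA (0.3 equiv), MeCN, 0 °C → rt
Reagents that add atoms: N-iodosuccinimide O=C1CCC(=O)N1I
Why: Electrophilic aromatic iodination at C6, the only remaining ring C–H, which is activated by the ortho 5-OH and the para pyranone oxygen.

Step 16
Reactants: 28 (10R)-5-hydroxy-6-iodo-2,2-dimethyl-10-propyl-2,3,9,10-tetrahydro-4H,8H-pyrano[2,3-f]chromene-4,8-dione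
Product: 29 (10R)-6-iodo-2,2-dimethyl-4,8-dioxo-10-propyl-2,3,9,10-tetrahydro-4H,8H-pyrano[2,3-f]chromen-5-yl acetate
Conditions: Ac2O (3 equiv), Et3N, DMAP (10 mol %), CH2Cl2, rt
Reagents that add atoms: acetic anhydride CC(=O)OC(C)=O
Why: DMAP-catalysed acetylation removes the acidic phenol proton that would quench the organozinc partner, and makes the iodoarene less electron-rich for oxidative addition.

## Prenyl donor

Step 17
Reactants: 30 3-methylbut-2-en-1-ol (prenol)
Product: 31 methyl 3-methylbut-2-en-1-yl carbonate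
Conditions: ClCO2Me (1.2 equiv), pyridine, CH2Cl2, 0 °C
Reagents that add atoms: methyl chloroformate COC(=O)Cl
Why: O-acylation of the allylic alcohol gives the ionisable carbonate that forms the π-prenylpalladium species and releases its own base.

## Union and endgame

Step 18
Reactants: 10 (1R,2R)-1-(iodomethyl)-3,3-dimethyl-2-(prop-1-en-2-yl)cyclobutane; 29 (10R)-6-iodo-2,2-dimethyl-4,8-dioxo-10-propyl-2,3,9,10-tetrahydro-4H,8H-pyrano[2,3-f]chromen-5-yl acetate
Product: 34 (10R)-6-{[(1S,2R)-3,3-dimethyl-2-(prop-1-en-2-yl)cyclobutyl]methyl}-2,2-dimethyl-4,8-dioxo-10-propyl-2,3,9,10-tetrahydro-4H,8H-pyrano[2,3-f]chromen-5-yl acetate, via cyclobutylmethyllithium 32 (not isolated), via cyclobutylmethylzinc chloride 33 (not isolated)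
Conditions: 10 (1.5 equiv), t-BuLi (3.0 equiv), Et2O/pentane, −78 °C, 15 min; ZnCl2 (1.6 equiv, THF), −78 → 0 °C; then 29, Pd(OAc)2 (5 mol %), SPhos (10 mol %), THF, rt → 45 °C
Reagents that add atoms: none
Why: Negishi cross-coupling, in which non-radical lithium–iodine exchange and immediate transmetalation give a covalent alkylzinc that tolerates ketone, lactone and acetate, and the bulky biarylphosphine speeds reductive elimination past β-hydride elimination, with no stereocentre involved.

Step 19
Reactants: 34 (10R)-6-{[(1S,2R)-3,3-dimethyl-2-(prop-1-en-2-yl)cyclobutyl]methyl}-2,2-dimethyl-4,8-dioxo-10-propyl-2,3,9,10-tetrahydro-4H,8H-pyrano[2,3-f]chromen-5-yl acetate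
Product: 35 methyl (3R)-3-(6-{[(1S,2R)-3,3-dimethyl-2-(prop-1-en-2-yl)cyclobutyl]methyl}-5,7-dihydroxy-2,2-dimethyl-4-oxochroman-8-yl)hexanoate
Conditions: K2CO3 (3 equiv), MeOH, 0 °C → rt; 0.5 M HCl to pH 4–5 at 0 °C; used directly
Reagents that add atoms: methanol CO
Why: Zemplén-type methanolysis cleaves both aryl esters (acetate and lactone) because the stabilised phenoxides are good leaving groups, and the conditions are too mild for retro-oxa-Michael opening of the chromanone.

Step 20
Reactants: 35 methyl (3R)-3-(6-{[(1S,2R)-3,3-dimethyl-2-(prop-1-en-2-yl)cyclobutyl]methyl}-5,7-dihydroxy-2,2-dimethyl-4-oxochroman-8-yl)hexanoate; 31 methyl 3-methylbut-2-en-1-yl carbonate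
Product: 36 methyl (3R)-3-[(6R)-6-{[(1S,2R)-3,3-dimethyl-2-(prop-1-en-2-yl)cyclobutyl]methyl}-5-hydroxy-2,2-dimethyl-6-(3-methylbut-2-en-1-yl)-4,7-dioxo-3,4,6,7-tetrahydro-2H-chromen-8-yl]hexanoate
Conditions: Pd2(dba)3·CHCl3 (2.5 mol %), DACH-phenyl Trost ligand (7.5 mol %, the enantiomer that delivers the (6R) product), 31 (1.2 equiv), toluene, 0 °C → rt; chromatography
Reagents that add atoms: none
Why: Dearomative Tsuji–Trost asymmetric allylic alkylation, in which C6 between the two phenolic oxygens attacks the unsubstituted terminus of the π-prenyl complex, O-prenyl ethers re-ionise under zerovalent palladium and funnel to the stable vinylogous acid, and the chiral pocket selects the nucleophile face to set (6R), any C6 epimer being a separable diastereomer.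

Step 21
Reactants: 36 methyl (3R)-3-[(6R)-6-{[(1S,2R)-3,3-dimethyl-2-(prop-1-en-2-yl)cyclobutyl]methyl}-5-hydroxy-2,2-dimethyl-6-(3-methylbut-2-en-1-yl)-4,7-dioxo-3,4,6,7-tetrahydro-2H-chromen-8-yl]hexanoate
Product: 37 (3R)-3-[(6R)-6-{[(1S,2R)-3,3-dimethyl-2-(prop-1-en-2-yl)cyclobutyl]methyl}-5-hydroxy-2,2-dimethyl-6-(3-methylbut-2-en-1-yl)-4,7-dioxo-3,4,6,7-tetrahydro-2H-chromen-8-yl]hexanoic acid (CNP0358381.1)
Conditions: LiOH (4 equiv), THF/MeOH/H2O 3:1:1, 0 °C → rt; 1 M HCl to pH 3 at 0 °C
Reagents that add atoms: lithium hydroxide [Li+].[OH-]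
Why: Saponification of the unhindered CH2CO2Me group, during which the core sits as its delocalised enolate and is therefore shielded from retro-Claisen or retro-oxa-Michael cleavage, no acid strong enough to cyclise the prenyl group is used, and all four stereocentres are non-epimerisable.

## Compound list
1 | 4,4-dimethylcyclopent-2-en-1-one | CC1(C)CC(=O)C=C1 | starting material
2 | potassium trifluoro(prop-1-en-2-yl)borate | [K+].C=C(C)[B-](F)(F)F | starting material
3 | (4R)-3,3-dimethyl-4-(prop-1-en-2-yl)cyclopentan-1-one | C=C(C)[C@H]1CC(=O)CC1(C)C | intermediate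
4 | (3R)-4,4-dimethyl-3-(prop-1-en-2-yl)-2-(trifluoroacetyl)cyclopentan-1-one | C=C(C)[C@H]1C(C(=O)C(F)(F)F)C(=O)CC1(C)C | intermediate
5 | (3R)-2-diazo-4,4-dimethyl-3-(prop-1-en-2-yl)cyclopentan-1-one | C=C(C)[C@H]1C(=[N+]=[N-])C(=O)CC1(C)C | intermediate
6 | [3,3-dimethyl-2-(prop-1-en-2-yl)cyclobutylidene]ketene, isopropenyl carbon configured as in 5 | C=C(C)[C@H]1C(=C=O)CC1(C)C | intermediate
7 | methyl (2R)-3,3-dimethyl-2-(prop-1-en-2-yl)cyclobutane-1-carboxylate, C1 epimer mixture | C=C(C)[C@H]1C(C(=O)OC)CC1(C)C | intermediate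
8 | methyl (1R,2R)-3,3-dimethyl-2-(prop-1-en-2-yl)cyclobutane-1-carboxylate (trans) | C=C(C)[C@H]1[C@H](C(=O)OC)CC1(C)C | intermediate
9 | [(1R,2R)-3,3-dimethyl-2-(prop-1-en-2-yl)cyclobutyl]methanol | C=C(C)[C@H]1[C@H](CO)CC1(C)C | intermediate
10 | (1R,2R)-1-(iodomethyl)-3,3-dimethyl-2-(prop-1-en-2-yl)cyclobutane | C=C(C)[C@H]1[C@H](CI)CC1(C)C | intermediate
11 | resorcinol | Oc1cccc(O)c1 | starting material
12 | 1,3-dimethoxybenzene | COc1cccc(OC)c1 | intermediate
13 | 2-(3,5-dimethoxyphenyl)-4,4,5,5-tetramethyl-1,3,2-dioxaborolane | COc1cc(OC)cc(B2OC(C)(C)C(C)(C)O2)c1 | intermediate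
14 | 3,5-dimethoxyphenol | COc1cc(O)cc(OC)c1 | intermediate
15 | methyl acetoacetate | CC(=O)CC(=O)OC | starting material
16 | iodoethane | CCI | starting material
17 | methyl acetoacetate dianion (sodium lithium salt) | [Na+].[Li+].[CH2-]C(=O)[CH-]C(=O)OC | intermediate
18 | methyl 3-oxohexanoate | CCCC(=O)CC(=O)OC | intermediate
19 | 5,7-dimethoxy-4-propyl-2H-chromen-2-one | CCCC1=CC(=O)Oc2cc(OC)cc(OC)c12 | intermediate
20 | (4R)-5,7-dimethoxy-4-propyl-4H-chromen-2-yl pinacol borate (boron enolate) | CCC[C@@H]1C=C(OB3OC(C)(C)C(C)(C)O3)Oc2cc(OC)cc(OC)c12 | intermediate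
21 | (4R)-5,7-dimethoxy-4-propylchroman-2-one | CCC[C@@H]1CC(=O)Oc2cc(OC)cc(OC)c12 | intermediate
22 | 3-methylbut-2-enoyl chloride | CC(C)=CC(=O)Cl | starting material
23 | (4R)-5,7-dimethoxy-8-(3-methylbut-2-enoyl)-4-propylchroman-2-one | CCC[C@@H]1CC(=O)Oc2c(C(=O)C=C(C)C)c(OC)cc(OC)c12 | intermediate
24 | methyl (3R)-3-[2-hydroxy-4,6-dimethoxy-3-(3-methylbut-2-enoyl)phenyl]hexanoate | CCC[C@H](CC(=O)OC)c1c(O)c(C(=O)C=C(C)C)c(OC)cc1OC | intermediate
25 | methyl (3R)-3-(5,7-dimethoxy-2,2-dimethyl-4-oxochroman-8-yl)hexanoate | CCC[C@H](CC(=O)OC)c1c(OC)cc(OC)c2c1OC(C)(C)CC2=O | intermediate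
26 | methyl (3R)-3-(5,7-dihydroxy-2,2-dimethyl-4-oxochroman-8-yl)hexanoate | CCC[C@H](CC(=O)OC)c1c(O)cc(O)c2c1OC(C)(C)CC2=O | intermediate
27 | (10R)-5-hydroxy-2,2-dimethyl-10-propyl-2,3,9,10-tetrahydro-4H,8H-pyrano[2,3-f]chromene-4,8-dione (chromanone whose 7-O and C8 are bridged by C(=O)CH2CH(n-Pr)) | CCC[C@@H]1CC(=O)Oc2cc(O)c3C(=O)CC(C)(C)Oc3c12 | intermediate
28 | 6-iodo derivative of 27 | CCC[C@@H]1CC(=O)Oc2c(I)c(O)c3C(=O)CC(C)(C)Oc3c12 | intermediate
29 | (10R)-6-iodo-2,2-dimethyl-4,8-dioxo-10-propyl-2,3,9,10-tetrahydro-4H,8H-pyrano[2,3-f]chromen-5-yl acetate | CCC[C@@H]1CC(=O)Oc2c(I)c(OC(C)=O)c3C(=O)CC(C)(C)Oc3c12 | intermediate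
30 | 3-methylbut-2-en-1-ol | CC(C)=CCO | starting material
31 | methyl 3-methylbut-2-en-1-yl carbonate | CC(C)=CCOC(=O)OC | intermediate
32 | {[3,3-dimethyl-2-(prop-1-en-2-yl)cyclobutyl]methyl}lithium, ring configuration as in 10 | [Li]C[C@@H]1CC(C)(C)[C@H]1C(C)=C | intermediate
33 | {[3,3-dimethyl-2-(prop-1-en-2-yl)cyclobutyl]methyl}zinc chloride, ring configuration as in 10 | Cl[Zn]C[C@@H]1CC(C)(C)[C@H]1C(C)=C | intermediate
34 | (10R)-6-{[(1S,2R)-3,3-dimethyl-2-(prop-1-en-2-yl)cyclobutyl]methyl}-2,2-dimethyl-4,8-dioxo-10-propyl-2,3,9,10-tetrahydro-4H,8H-pyrano[2,3-f]chromen-5-yl acetate | CCC[C@@H]1CC(=O)Oc2c(C[C@@H]4CC(C)(C)[C@H]4C(C)=C)c(OC(C)=O)c3C(=O)CC(C)(C)Oc3c12 | intermediate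
35 | methyl (3R)-3-(6-{[(1S,2R)-3,3-dimethyl-2-(prop-1-en-2-yl)cyclobutyl]methyl}-5,7-dihydroxy-2,2-dimethyl-4-oxochroman-8-yl)hexanoate | CCC[C@H](CC(=O)OC)c1c(O)c(C[C@@H]3CC(C)(C)[C@H]3C(C)=C)c(O)c2c1OC(C)(C)CC2=O | intermediate
36 | methyl ester of the target, (3R,6R,1S,2R) | C=C(C)[C@H]1[C@H](C[C@]2(CC=C(C)C)C(=O)C([C@H](CCC)CC(=O)OC)=C3OC(C)(C)CC(=O)C3=C2O)CC1(C)C | intermediate
37 | (3R)-3-[(6R)-6-{[(1S,2R)-3,3-dimethyl-2-(prop-1-en-2-yl)cyclobutyl]methyl}-5-hydroxy-2,2-dimethyl-6-(3-methylbut-2-en-1-yl)-4,7-dioxo-3,4,6,7-tetrahydro-2H-chromen-8-yl]hexanoic acid | C=C(C)[C@H]1[C@H](C[C@]2(CC=C(C)C)C(=O)C([C@H](CCC)CC(=O)O)=C3OC(C)(C)CC(=O)C3=C2O)CC1(C)C | target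

## Step count and risks
Total step count: 21.
Longest linear sequence: 13 steps (7, 8, 10, 11, 12, 13, 14, 15, 16, 18, 19, 20, 21).

**Step 20, dearomative prenylation.**
- Why it may fail: the reaction must favour C over O and the linear over the branched product. It must also distinguish two nucleophile faces that differ only through remote substituents.
- Fallback: it sets out from 35 and comes back at 36.
- 35 is first allylated with allyl methyl carbonate under Pd2(dba)3·CHCl3 and the Trost ligand, used as whichever enantiomer delivers F1. The unsubstituted π-allyl unit has no regiochemical ambiguity and is the best-precedented case for face selection of a prochiral nucleophile.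
- This gives the 6-allyl dienone methyl ester F1, with C6 arranged in space as in 36.
- F1 is then converted to 36 by cross-metathesis with excess 2-methylbut-2-ene and second-generation Grubbs catalyst in CH2Cl2 at 40 °C. The hindered isopropenyl group next to the quaternary ring carbon does not take part.

**Step 18, Negishi coupling.**
- Why it may fail: the cyclobutylmethyl-metal can open with strain release to an allyl-stabilised anion before it reaches zinc. The iodoarene also carries two ortho substituents.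
- Fallback: it sets out from 9 and 27 and comes back at 35, avoiding any carbanion or radical next to the four-membered ring.
- 9 is oxidised with Dess–Martin periodinane and NaHCO3 to (1R,2R)-3,3-dimethyl-2-(prop-1-en-2-yl)cyclobutane-1-carbaldehyde F2.
- 27 is opened with K2CO3 in MeOH to 26, which is isolated this time.
- 26 and F2 are combined with L-proline (20 mol %) and diethyl 2,6-dimethyl-1,4-dihydropyridine-3,5-dicarboxylate in CH2Cl2/EtOH.
- Knoevenagel-type condensation at C6, the only free ring carbon, gives the ortho-quinone methide F3. Transfer hydrogenation reduces F3 in situ to 35.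
- The epimerisable aldehyde α-carbon rests in the wanted trans form.

**Step 1, asymmetric isopropenyl addition.**
- Why it may fail: the β-carbon is neopentyl, and the α-branched alkenylboron reagent is prone to protodeboronation.
- Fallback: it sets out from 1 and comes back at 3.
- Isopropenylmagnesium bromide with CuBr·SMe2 (10 mol %) in THF at −40 °C gives racemic 3,3-dimethyl-4-(prop-1-en-2-yl)cyclopentan-1-one F4.
- Addition of (S)-N,S-dimethyl-S-phenylsulfoximine, lithiated with n-BuLi, gives two diastereomeric series that are separated on silica. These are the β-hydroxysulfoximine of the (4R)-ketone F5 and the β-hydroxysulfoximine of the (4S)-ketone F6, which is discarded.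
- Thermolysis of F5 in refluxing 2-butanol (Johnson ketone resolution) releases enantiopure 3.

## Further compounds
F1 | step 20 | methyl (3R)-3-[6-allyl-6-{[(1S,2R)-3,3-dimethyl-2-(prop-1-en-2-yl)cyclobutyl]methyl}-5-hydroxy-2,2-dimethyl-4,7-dioxo-3,4,6,7-tetrahydro-2H-chromen-8-yl]hexanoate, C6 arranged as in 36 | C=C(C)[C@H]1[C@H](C[C@]2(CC=C)C(=O)C([C@H](CCC)CC(=O)OC)=C3OC(C)(C)CC(=O)C3=C2O)CC1(C)C
F2 | step 18 | (1R,2R)-3,3-dimethyl-2-(prop-1-en-2-yl)cyclobutane-1-carbaldehyde | C=C(C)[C@H]1[C@H](C=O)CC1(C)C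
F3 | step 18 | ortho-quinone methide from 26 and F2 (6-cyclobutylmethylidene-5-hydroxy-4,7-dioxo form) | CCC[C@H](CC(=O)OC)C1=C2OC(C)(C)CC(=O)C2=C(O)C(=C[C@@H]3CC(C)(C)[C@H]3C(C)=C)C1=O
F4 | step 1 | racemic 3,3-dimethyl-4-(prop-1-en-2-yl)cyclopentan-1-one | C=C(C)C1CC(=O)CC1(C)C
F5 | step 1 | (4R)-3,3-dimethyl-1-{[(S)-N-methyl-S-phenylsulfonimidoyl]methyl}-4-(prop-1-en-2-yl)cyclopentan-1-ol | C=C(C)[C@H]1CC(O)(C[S@@](=O)(=NC)c2ccccc2)CC1(C)C
F6 | step 1 | (4S)-3,3-dimethyl-1-{[(S)-N-methyl-S-phenylsulfonimidoyl]methyl}-4-(prop-1-en-2-yl)cyclopentan-1-ol | C=C(C)[C@@H]1CC(O)(C[S@@](=O)(=NC)c2ccccc2)CC1(C)C
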